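**Retrosynthetic overview**
1. C10′–C11′ of the diene: Heck coupling of styrene with an (E)-alkenyl iodide made from a terminal alkyne; the CO2H comes from oxidation of a 2-hydroxyethyl arm.
2. 1,2-Dioxolane (the only ring, closed in step 5): C5–O by cobalt-hydride hydrogen-atom transfer / radical–polar crossover cyclisation of a tertiary silyl peroxide onto a trisubstituted alkene; C3–OO by Co/O2/Et3SiH radical peroxidation of the 1,1-disubstituted alkene of the same skipped diene.
3. Skipped diene: Negishi coupling of the isoprenol-derived allylzinc with an enol triflate.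
4. Enol triflate and the side-chain methyl stereocentre: Cu/Josiphos conjugate addition of an alkyl Grignard reagent (from 1,6-dibromohexane and TMS-acetylene) to pent-3-en-2-one, with the enolate trapped as its triflate.

Assumption: (S,R)-Josiphos (step 2) is taken to give the 4R adduct; if a trial run shows the opposite sense, the mirror-image ligand is used. For Co(salen) (step 5), the sense of induction is to be established in a trial run.

**Step 1**
Reactants: 1 1,6-dibromohexane; 2 ethynyltrimethylsilane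
Product: 4 (8-bromooct-1-yn-1-yl)trimethylsilane, via lithium (trimethylsilyl)acetylide 3 (not isolated)
Conditions: 2, n-BuLi, THF, −78 °C; then 1 (3 equiv), DMPU, −78 °C → rt
Reagents that add atoms: none
Why: SN2 alkylation of a lithium acetylide by a primary bromide, with excess dibromide enforcing monoalkylation; no stereocentre is formed.

**Step 2**
Reactants: 4 (8-bromooct-1-yn-1-yl)trimethylsilane; 5 (E)-pent-3-en-2-one
Product: 8 (2Z,4R)-4-methyl-12-(trimethylsilyl)dodec-2-en-11-yn-2-yl trifluoromethanesulfonate, via Grignard reagent 6 (not isolated), via magnesium enolate 7 (not isolated)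
Conditions: 4, Mg, t-BuOMe, rt; then 5, CuBr·SMe2 (5 mol %), (S,R)-Josiphos (6 mol %), −75 °C; then PhNTf2, THF–DMPU, −75 → 0 °C
Reagents that add atoms: N-phenylbis(trifluoromethanesulfonimide) O=S(=O)(N(c1ccccc1)S(=O)(=O)C(F)(F)F)C(F)(F)F
Why: Copper/Josiphos-catalysed asymmetric conjugate addition of a primary alkyl Grignard reagent to an acyclic methyl enone (Feringa) sets C4 as R by catalyst control (≥90 % ee expected), and the regiodefined magnesium enolate is O-triflated in the same flask, which fixes the double bond on the side-chain side of the future C5 (its geometry does not matter later).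

**Step 3**
Reactants: 8 (2Z,4R)-4-methyl-12-(trimethylsilyl)dodec-2-en-11-yn-2-yl trifluoromethanesulfonate; 9 3-methylbut-3-en-1-ol
Product: 13 (5Z,7R)-5,7-dimethyl-3-methylidene-15-(trimethylsilyl)pentadec-5-en-14-yn-1-yl acetate, via dilithiated isoprenol 10 (not isolated), via allylzinc reagent 11 (not isolated), via lithium alkoxide of the coupled dienol 12 (not isolated)
Conditions: 9, n-BuLi (2.1 equiv), TMEDA, Et2O/hexane, 0 °C → rt; ZnCl2, THF, 0 °C; then 8, Pd(PPh3)4 (5 mol %), THF, 40 °C; then Ac2O, DMAP, 0 °C → rt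
Reagents that add atoms: acetic anhydride CC(=O)OC(C)=O
Why: The known isoprenol dianion is transmetallated to an allylzinc whose two termini are identical, so its Negishi coupling with the enol triflate can give only one skipped diene (vinyl geometry retained, stereocentre untouched), and acetylating the alkoxide in the quench masks the hydroxyl that would otherwise compete as a nucleophile in step 5.

**Step 4**
Reactants: 13 (5Z,7R)-5,7-dimethyl-3-methylidene-15-(trimethylsilyl)pentadec-5-en-14-yn-1-yl acetate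
Product: 14 (3RS,5Z,7R)-3,5,7-trimethyl-3-[(triethylsilyl)peroxy]-15-(trimethylsilyl)pentadec-5-en-14-yn-1-yl acetate
Conditions: Co(thd)2 (10 mol %), Et3SiH (2 equiv), O2 (1 atm), DCE, rt
Reagents that add atoms: dioxygen O=O; triethylsilane CC[SiH](CC)CC
Why: Isayama–Mukaiyama hydroperoxysilylation, in which Co–H hydrogen-atom transfer to the unhindered 1,1-disubstituted alkene gives the tertiary C3 radical that captures O2 while the hindered trisubstituted alkene, silyl alkyne and acetate stay intact, so the C3–OO bond and the C3 methyl group are created together; C3 forms without control (about 1:1) and is sorted out after ring closure.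

**Step 5**
Reactants: 14 (3RS,5Z,7R)-3,5,7-trimethyl-3-[(triethylsilyl)peroxy]-15-(trimethylsilyl)pentadec-5-en-14-yn-1-yl acetate
Product: 15 2-[(3S,5R)-3,5-dimethyl-5-[(2R)-2-methyl-10-(trimethylsilyl)dec-9-yn-1-yl]-1,2-dioxolan-3-yl]ethyl acetate
Conditions: Co(II)(salen) [Jacobsen ligand] (10 mol %, the enantiomer that favours 5R), N-fluoro-2,4,6-trimethylpyridinium triflate (2 equiv), PhSiH3 (1.5 equiv), PhCF3, 0 °C → rt, Ar; then chromatography (preparative HPLC if needed)
Reagents that add atoms: none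
Why: Proposed new method: cobalt-hydride hydrogen-atom transfer to the trisubstituted alkene (H to C6) gives the tertiary C5 radical, which is oxidised through an alkyl–Co(IV)/carbocation (radical–polar crossover) and captured in a five-membered mode by the distal oxygen of the silyl peroxide with loss of Et3Si+, the closest known reactions being Co(salen)/N-fluoropyridinium/silane hydroalkoxylations of unactivated alkenes (including cyclisations of O-silyl ethers with loss of silicon) and the capture of tertiary cations by silyl peroxides in peroxycarbenium–alkene annulations; C5 is created here with no substrate control, the chiral salen ligand is intended (unproven at a fully substituted centre) to bias it towards 5R, and the isomer with the two ring methyl groups cis (15) is separated from the trans isomer by chromatography and from any 5-epi series by preparative HPLC.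

**Step 6**
Reactants: 15 2-[(3S,5R)-3,5-dimethyl-5-[(2R)-2-methyl-10-(trimethylsilyl)dec-9-yn-1-yl]-1,2-dioxolan-3-yl]ethyl acetate
Product: 16 2-[(3S,5R)-3,5-dimethyl-5-[(2R)-2-methyldec-9-yn-1-yl]-1,2-dioxolan-3-yl]ethan-1-ol
Conditions: K2CO3, MeOH, rt
Reagents that add atoms: none
Why: Methanolysis removes the acetate and protodesilylates the alkyne in one operation, and the doubly tertiary peroxide has no α-hydrogen for a Kornblum–DeLaMare pathway, so it and all stereocentres are untouched.

**Step 7**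
Reactants: 16 2-[(3S,5R)-3,5-dimethyl-5-[(2R)-2-methyldec-9-yn-1-yl]-1,2-dioxolan-3-yl]ethan-1-ol
Product: 18 2-[(3S,5R)-5-[(2R,9E)-10-iodo-2-methyldec-9-en-1-yl]-3,5-dimethyl-1,2-dioxolan-3-yl]ethan-1-ol, via alkenylzirconocene 17 (not isolated)
Conditions: Cp2Zr(H)Cl (2.3 equiv), THF, rt; then I2, 0 °C
Reagents that add atoms: iodine II
Why: Schwartz hydrozirconation (syn, Zr at the terminal carbon) followed by iodinolysis with retention gives the (E)-alkenyl iodide, with one equivalent of reagent consumed by the alcohol and the doubly tertiary peroxide shielded from Zr–H much as di-tert-butyl peroxide resists hydride reagents.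

**Step 8**
Reactants: 18 2-[(3S,5R)-5-[(2R,9E)-10-iodo-2-methyldec-9-en-1-yl]-3,5-dimethyl-1,2-dioxolan-3-yl]ethan-1-ol
Product: 20 2-[(3R,5R)-5-[(2R,9E)-10-iodo-2-methyldec-9-en-1-yl]-3,5-dimethyl-1,2-dioxolan-3-yl]acetic acid, via aldehyde 19 (not isolated)
Conditions: TEMPO (20 mol %), PhI(OAc)2 (2.5 equiv), MeCN/H2O 1:1, rt
Reagents that add atoms: water O
Why: TEMPO/PhI(OAc)2 (oxoammonium) oxidation of the primary alcohol through the aldehyde hydrate gives the acid under near-neutral conditions that leave the peroxide and alkenyl iodide alone, and C3 is now called 3R only because the CIP priorities change.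

**Step 9**
Reactants: 20 2-[(3R,5R)-5-[(2R,9E)-10-iodo-2-methyldec-9-en-1-yl]-3,5-dimethyl-1,2-dioxolan-3-yl]acetic acid; 21 styrene
Product: 22 2-[(3R,5R)-3,5-dimethyl-5-[(2R,9E,11E)-2-methyl-12-phenyldodeca-9,11-dien-1-yl]-1,2-dioxolan-3-yl]acetic acid
Conditions: 21 (3 equiv), Pd(OAc)2 (5 mol %), K2CO3 (3 equiv), n-Bu4NCl, DMF, 40 °C, dark; then aq. citric acid
Reagents that add atoms: none
Why: Heck reaction under Jeffery conditions, in which syn-carbopalladation at the terminal carbon of styrene and syn-β-hydride elimination give the (9E,11E)-diene with retention of the iodide geometry, and dialkyl peroxides tolerate Pd(0) at this temperature.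

**Compound list**
1 | 1,6-dibromohexane | BrCCCCCCBr | starting material
2 | ethynyltrimethylsilane | C#C[Si](C)(C)C | starting material
3 | lithium (trimethylsilyl)acetylide | [Li]C#C[Si](C)(C)C | intermediate
4 | (8-bromooct-1-yn-1-yl)trimethylsilane | C[Si](C)(C)C#CCCCCCCBr | intermediate
5 | (E)-pent-3-en-2-one | C/C=C/C(C)=O | starting material
6 | [8-(trimethylsilyl)oct-7-yn-1-yl]magnesium bromide | C[Si](C)(C)C#CCCCCCC[Mg]Br | intermediate
7 | bromomagnesium (2Z,4R)-4-methyl-12-(trimethylsilyl)dodec-2-en-11-yn-2-olate (Z major) | C/C(O[Mg]Br)=C/[C@H](C)CCCCCCC#C[Si](C)(C)C | intermediate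
8 | (2Z,4R)-4-methyl-12-(trimethylsilyl)dodec-2-en-11-yn-2-yl trifluoromethanesulfonate | C/C(OS(=O)(=O)C(F)(F)F)=C/[C@H](C)CCCCCCC#C[Si](C)(C)C | intermediate
9 | 3-methylbut-3-en-1-ol (isoprenol) | C=C(C)CCO | starting material
10 | lithium 3-(lithiomethyl)but-3-en-1-olate | [Li]CC(=C)CCO[Li] | intermediate
11 | chloro[2-(2-lithiooxyethyl)prop-2-en-1-yl]zinc | Cl[Zn]CC(=C)CCO[Li] | intermediate
12 | lithium (5Z,7R)-5,7-dimethyl-3-methylidene-15-(trimethylsilyl)pentadec-5-en-14-yn-1-olate | [Li]OCCC(=C)C/C(C)=C\[C@H](C)CCCCCCC#C[Si](C)(C)C | intermediate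
13 | (5Z,7R)-5,7-dimethyl-3-methylidene-15-(trimethylsilyl)pentadec-5-en-14-yn-1-yl acetate | CC(=O)OCCC(=C)C/C(C)=C\[C@H](C)CCCCCCC#C[Si](C)(C)C | intermediate
14 | (3RS,5Z,7R)-3,5,7-trimethyl-3-[(triethylsilyl)peroxy]-15-(trimethylsilyl)pentadec-5-en-14-yn-1-yl acetate (C3 epimers) | CC(=O)OCCC(C)(OO[Si](CC)(CC)CC)C/C(C)=C\[C@H](C)CCCCCCC#C[Si](C)(C)C | intermediate
15 | 2-[(3S,5R)-3,5-dimethyl-5-[(2R)-2-methyl-10-(trimethylsilyl)dec-9-yn-1-yl]-1,2-dioxolan-3-yl]ethyl acetate (3S here is the same spatial arrangement as 3R in the target) | C[C@H](CCCCCCC#C[Si](C)(C)C)C[C@]1(C)C[C@](C)(CCOC(C)=O)OO1 | intermediate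
16 | 2-[(3S,5R)-3,5-dimethyl-5-[(2R)-2-methyldec-9-yn-1-yl]-1,2-dioxolan-3-yl]ethan-1-ol | C[C@H](CCCCCCC#C)C[C@]1(C)C[C@](C)(CCO)OO1 | intermediate
17 | (E)-alkenyl(chlorido)zirconocene of 16, O-zirconated | C[C@H](CCCCCC/C=C/[Zr](Cl)(C1C=CC=C1)C1C=CC=C1)C[C@]1(C)C[C@](C)(CCO[Zr](Cl)(C2C=CC=C2)C2C=CC=C2)OO1 | intermediate
18 | 2-[(3S,5R)-5-[(2R,9E)-10-iodo-2-methyldec-9-en-1-yl]-3,5-dimethyl-1,2-dioxolan-3-yl]ethan-1-ol | C[C@H](CCCCCC/C=C/I)C[C@]1(C)C[C@](C)(CCO)OO1 | intermediate
19 | 2-[(3R,5R)-5-[(2R,9E)-10-iodo-2-methyldec-9-en-1-yl]-3,5-dimethyl-1,2-dioxolan-3-yl]acetaldehyde | C[C@H](CCCCCC/C=C/I)C[C@]1(C)C[C@](C)(CC=O)OO1 | intermediate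
20 | 2-[(3R,5R)-5-[(2R,9E)-10-iodo-2-methyldec-9-en-1-yl]-3,5-dimethyl-1,2-dioxolan-3-yl]acetic acid | C[C@H](CCCCCC/C=C/I)C[C@]1(C)C[C@](C)(CC(=O)O)OO1 | intermediate
21 | styrene | C=Cc1ccccc1 | starting material
22 | 2-[(3R,5R)-3,5-dimethyl-5-[(2R,9E,11E)-2-methyl-12-phenyldodeca-9,11-dien-1-yl]-1,2-dioxolan-3-yl]acetic acid | C[C@H](CCCCCC/C=C/C=C/c1ccccc1)C[C@]1(C)C[C@](C)(CC(=O)O)OO1 | target

**Totals**
Total step count: 9. Longest linear sequence: 9 (1/2 → 22).

**Steps most likely to fail, with fallbacks**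

Step 5 (untested ring closure; C5 not reliably controlled). The fallback sets out from 14 and comes back at 15. HF·pyridine (THF, 0 °C) frees the tertiary hydroperoxide, (3RS,5Z,7R)-3-hydroperoxy-3,5,7-trimethyl-15-(trimethylsilyl)pentadec-5-en-14-yn-1-yl acetate F1. Hg(OAc)2 with catalytic HClO4 in CH2Cl2 then effects a polar, Markovnikov 5-exo cycloperoxymercuration (Bloodworth type) to the 1′-(acetoxymercurio) derivative of the dioxolane acetate F2. NaBH4 in aqueous NaOH at 0 °C (high hydride concentration to outrun epoxide formation) replaces mercury by hydrogen and gives 15 after the same separation of isomers.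

Step 2 (enantioselectivity with this small enone; in-flask triflation of a magnesium enolate). The fallback sets out from 4 and 5 and comes back at 8. The same conjugate addition is quenched with Me3SiCl/Et3N to give the isolable silyl enol ether, trimethyl{[(2Z,4R)-4-methyl-12-(trimethylsilyl)dodec-2-en-11-yn-2-yl]oxy}silane F3, on which the ee can be checked. MeLi (THF, 0 °C) regenerates the regiodefined enolate, lithium (2Z,4R)-4-methyl-12-(trimethylsilyl)dodec-2-en-11-yn-2-olate F4, which PhNTf2 converts cleanly to 8.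

Step 7 (Zr–H in the presence of the peroxide). The fallback makes the alkenyl iodide before any O–O bond exists; it sets out from 13 and comes back at 18.
- K2CO3/MeOH gives (5Z,7R)-5,7-dimethyl-3-methylidenepentadec-5-en-14-yn-1-ol F5.
- Cp2Zr(H)Cl then I2 gives (5Z,7R,14E)-15-iodo-5,7-dimethyl-3-methylidenepentadeca-5,14-dien-1-ol F6.
- Ac2O/pyridine gives (5Z,7R,14E)-15-iodo-5,7-dimethyl-3-methylidenepentadeca-5,14-dien-1-yl acetate F7.
- The conditions of step 4 give (3RS,5Z,7R,14E)-15-iodo-3,5,7-trimethyl-3-[(triethylsilyl)peroxy]pentadeca-5,14-dien-1-yl acetate F8.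
- The conditions of step 5 give 2-[(3S,5R)-5-[(2R,9E)-10-iodo-2-methyldec-9-en-1-yl]-3,5-dimethyl-1,2-dioxolan-3-yl]ethyl acetate F9.
- K2CO3/MeOH gives 18.

**Further compounds**
F1 | step 5 | (3RS,5Z,7R)-3-hydroperoxy-3,5,7-trimethyl-15-(trimethylsilyl)pentadec-5-en-14-yn-1-yl acetate | CC(=O)OCCC(C)(OO)C/C(C)=C\[C@H](C)CCCCCCC#C[Si](C)(C)C
F2 | step 5 | 1′-(acetoxymercurio) derivative of 15 (ring as in 15, both C1′ epimers) | C[C@H](CCCCCCC#C[Si](C)(C)C)C([Hg]OC(C)=O)[C@]1(C)C[C@](C)(CCOC(C)=O)OO1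
F3 | step 2 | trimethyl{[(2Z,4R)-4-methyl-12-(trimethylsilyl)dodec-2-en-11-yn-2-yl]oxy}silane | C/C(O[Si](C)(C)C)=C/[C@H](C)CCCCCCC#C[Si](C)(C)C
F4 | step 2 | lithium (2Z,4R)-4-methyl-12-(trimethylsilyl)dodec-2-en-11-yn-2-olate | C/C(O[Li])=C/[C@H](C)CCCCCCC#C[Si](C)(C)C
F5 | step 7 | (5Z,7R)-5,7-dimethyl-3-methylidenepentadec-5-en-14-yn-1-ol | OCCC(=C)C/C(C)=C\[C@H](C)CCCCCCC#C
F6 | step 7 | (5Z,7R,14E)-15-iodo-5,7-dimethyl-3-methylidenepentadeca-5,14-dien-1-ol | OCCC(=C)C/C(C)=C\[C@H](C)CCCCCC/C=C/I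
F7 | step 7 | (5Z,7R,14E)-15-iodo-5,7-dimethyl-3-methylidenepentadeca-5,14-dien-1-yl acetate | CC(=O)OCCC(=C)C/C(C)=C\[C@H](C)CCCCCC/C=C/I
F8 | step 7 | (3RS,5Z,7R,14E)-15-iodo-3,5,7-trimethyl-3-[(triethylsilyl)peroxy]pentadeca-5,14-dien-1-yl acetate | CC(=O)OCCC(C)(OO[Si](CC)(CC)CC)C/C(C)=C\[C@H](C)CCCCCC/C=C/I
F9 | step 7 | 2-[(3S,5R)-5-[(2R,9E)-10-iodo-2-methyldec-9-en-1-yl]-3,5-dimethyl-1,2-dioxolan-3-yl]ethyl acetate | C[C@H](CCCCCC/C=C/I)C[C@]1(C)C[C@](C)(CCOC(C)=O)OO1
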